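**Retrosynthetic overview**
1. The strategy rests on the C3–C7 stretch of the nine-membered lactone ring (C1 carbonyl, C2–C8, O9). C3 (aldehyde level), C4–Me, C5–O, C6–Me and C7 with its oxygen O7 are the five carbons and the ring oxygen of a 3,5-dimethyl-2,3-dihydropyran-4-one (O7 ring oxygen, C5 ketone, C3 enol-ether carbon).
2. Late bonds: the Z-alkene from the C2′–C3′ alkyne (last step), the O7–C1′ ester from ynoic acid 35, and O9–C1 by macrolactonisation of seco acid 28.
3. C2–C3 comes from an auxiliary-controlled syn propionate aldol on the acyclic C3 aldehyde 21, which is the opened and protected form of lactol 18.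
4. C4–O comes from epoxidation of glycal 16, and C5 from 1,2-reduction and inversion of pyranone 10. Pyranone 10 comes from the hetero-Diels–Alder union of aldehyde 3 (C7, C8) and diene 8 (C3–C6).
5. Ring order: the pyran ring is formed first (step 6) and opened again in step 14; the nine-membered lactone is formed second (step 21).

Key step: step 6

Remark on numbering and drawing: target locants (C1–C8, O9, C1′–C8′) are used for all intermediates. In a zigzag drawn from C1 (left) to C8 with C2 as an upper vertex, 2-Me, 3-O, 4-O, 5-O, 6-Me and 7-O point to the rear and 4-Me and 8-O point to the front. All acyclic intermediates keep this arrangement.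
Assumption: 22 and 32 are purchased, and DMDO is used as a freshly prepared acetone solution.

**Step 1**
Reactants: 1 ethyl (S)-lactate
Product: 2 ethyl (S)-2-(tert-butyldiphenylsilyloxy)propanoate
Conditions: TBDPSCl, imidazole, DMF, 0 °C → rt
Reagents that add atoms: tert-butyl(chloro)diphenylsilane, CC(C)(C)[Si](Cl)(c1ccccc1)c1ccccc1
Why: Imidazole-promoted O-silylation leaves C8 untouched and installs the bulky, weakly basic ether that later disfavours chelation.

**Step 2**
Reactants: 2 ethyl (S)-2-(tert-butyldiphenylsilyloxy)propanoate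
Product: 3 (S)-2-(tert-butyldiphenylsilyloxy)propanal
Conditions: i-Bu2AlH, CH2Cl2, −78 °C; MeOH, aq. potassium sodium tartrate
Reagents that add atoms: none
Why: Partial ester reduction stops at the aluminium hemiacetal at low temperature, and the α-silyloxy aldehyde keeps its configuration if it is used promptly.

**Step 3**
Reactants: 4 pentan-3-one
Product: 6 1-hydroxy-2-methylpent-1-en-3-one, via sodium enolate 5 (not isolated)
Conditions: HCO2Et, NaH, Et2O, 0 °C → rt; cold aq. HCl
Reagents that add atoms: ethyl formate, CCOC=O; sodium hydride, [H-].[Na+] (sodium only in 5)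
Why: Crossed Claisen formylation of the symmetrical ketone with a non-enolisable formate is driven by formation of the stabilised β-keto aldehyde enolate.

**Step 4**
Reactants: 6 1-hydroxy-2-methylpent-1-en-3-one
Product: 7 (E)-1-methoxy-2-methylpent-1-en-3-one
Conditions: Me2SO4, K2CO3, acetone, reflux
Reagents that add atoms: dimethyl sulfate, COS(=O)(=O)OC
Why: O-alkylation of the vinylogous acid with a hard methylating agent gives the more stable E β-methoxy enone.

**Step 5**
Reactants: 7 (E)-1-methoxy-2-methylpent-1-en-3-one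
Product: 8 (1E,3Z)-1-methoxy-2-methyl-3-(trimethylsilyloxy)penta-1,3-diene
Conditions: TMSOTf, Et3N, Et2O, 0 °C
Reagents that add atoms: trimethylsilyl trifluoromethanesulfonate, C[Si](C)(C)OS(=O)(=O)C(F)(F)F
Why: Soft enolisation and enol silylation at the only enolisable position gives the Z silyl enol ether (minimised allylic strain), and with it the 1-alkoxy-3-silyloxy diene.

**Step 6**
Reactants: 3 (S)-2-(tert-butyldiphenylsilyloxy)propanal; 8 (1E,3Z)-1-methoxy-2-methyl-3-(trimethylsilyloxy)penta-1,3-diene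
Product: 10 (2R,3R)-2-[(1S)-1-(tert-butyldiphenylsilyloxy)ethyl]-3,5-dimethyl-2,3-dihydro-4H-pyran-4-one, via all-cis cycloadduct 9 (not isolated)
Conditions: Eu(fod)3 [tris(6,6,7,7,8,8,8-heptafluoro-2,2-dimethyloctane-3,5-dionato)europium] (5–10 mol %), CH2Cl2, rt; then TFA (cat.), CH2Cl2, 0 °C
Reagents that add atoms: none
Why: The europium chelate binds the aldehyde oxygen as a mild monodentate Lewis acid, and the electron-rich diene adds in a concerted but asynchronous [4+2] hetero-Diels–Alder cyclocondensation in which C6–C7 forms ahead of O7–C3. The six-membered ring (C3–C7 and O7) is closed by the cycloaddition itself to give enol ether 9, from which catalytic acid expels MeOSiMe3 and unveils the vinylogous ester 10 without any protonation at carbon. For C6 relative to C7, the metal-bearing lone pair sits exo and the C8 residue endo, and since the methyl at the Z enol silane terminus is an outside substituent this gives the 2,3-cis ring relationship. For C7 relative to C8, the non-chelating OTBDPS group makes the aldehyde react through the polar Felkin–Anh rotamer (C–OSi perpendicular to C=O, diene passing the C8 hydrogen), which gives the 7,8-anti diol pattern, that is 7R from 8S. The step therefore needs endo over exo, pericyclic over stepwise aldol (which leads to trans products) and Felkin over chelate selectivity, and these are secured by the weak lanthanide Lewis acid, the diene geometry and the bulky silyl ether respectively. The acid treatment is kept short and cold because C6 is now α to a ketone and could epimerise.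

**Step 7**
Reactants: 10 cis-dihydropyranone
Product: 11 (2R,3S,4R)-2-[(1S)-1-(tert-butyldiphenylsilyloxy)ethyl]-3,5-dimethyl-3,4-dihydro-2H-pyran-4-ol
Conditions: NaBH4, CeCl3·7H2O, MeOH/CH2Cl2, −78 °C
Reagents that add atoms: none
Why: In the Luche 1,2-reduction hydride attacks C5 from the face opposite the pseudo-axial C6 methyl, so the all-cis 5R alcohol should form, which is the C5 epimer of what the target needs.

**Step 8**
Reactants: 11 all-cis allylic alcohol
Product: 12 (2R,3S,4S)-2-[(1S)-1-(tert-butyldiphenylsilyloxy)ethyl]-3,5-dimethyl-3,4-dihydro-2H-pyran-4-yl 4-nitrobenzoate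
Conditions: 4-O2NC6H4CO2H, PPh3, DIAD, toluene, −20 °C → rt
Reagents that add atoms: 4-nitrobenzoic acid, OC(=O)c1ccc(cc1)[N+](=O)[O-]
Why: Mitsunobu inversion with an acidic carboxylate displaces the oxyphosphonium group by SN2 from the open face anti to the C6 methyl and C7 side chain and sets 5S, while low temperature and a non-polar solvent hold back attack at C3 with allylic shift.

**Step 9**
Reactants: 12 inverted 4-nitrobenzoate
Product: 13 (2R,3S,4S)-2-[(1S)-1-hydroxyethyl]-3,5-dimethyl-3,4-dihydro-2H-pyran-4-yl 4-nitrobenzoate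
Conditions: TBAF/AcOH (1:1), THF, rt → 40 °C
Reagents that add atoms: none
Why: Buffered fluoride desilylation spares the ester and the acid-labile glycal, and it is done here because a TBDPS ether could not later be removed selectively beside the silyl ethers planned for O3–O5.

**Step 10**
Reactants: 13 C8 alcohol
Product: 14 (2R,3S,4S)-2-[(1S)-1-(benzyloxymethoxy)ethyl]-3,5-dimethyl-3,4-dihydro-2H-pyran-4-yl 4-nitrobenzoate
Conditions: BOMCl, i-Pr2NEt, n-Bu4NI (cat.), CH2Cl2, 0 → 40 °C
Reagents that add atoms: benzyl chloromethyl ether, ClCOCc1ccccc1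
Why: Alkylation with an α-chloro ether under amine base needs neither alkoxide nor acid, so the ester and enol ether survive, and the BOM acetal (removed by hydrogenolysis) is orthogonal to all later silyl ethers.

**Step 11**
Reactants: 14 BOM ether ester
Product: 15 (2R,3S,4S)-2-[(1S)-1-(benzyloxymethoxy)ethyl]-3,5-dimethyl-3,4-dihydro-2H-pyran-4-ol
Conditions: K2CO3 (cat.), MeOH, 0 °C → rt
Reagents that add atoms: none
Why: Zemplén-type transesterification of the activated aryl ester cleaves the acyl–oxygen bond, so C5 keeps its configuration.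

**Step 12**
Reactants: 15 5S allylic alcohol
Product: 16 (2R,3R,4S)-2-[(1S)-1-(benzyloxymethoxy)ethyl]-4-(tert-butyldimethylsilyloxy)-3,5-dimethyl-3,4-dihydro-2H-pyran
Conditions: TBSOTf, 2,6-lutidine, CH2Cl2, −78 → 0 °C
Reagents that add atoms: tert-butyldimethylsilyl trifluoromethanesulfonate, CC(C)(C)[Si](C)(C)OS(=O)(=O)C(F)(F)F
Why: Silyl triflate silylation covers the hindered pseudo-axial alcohol while the base keeps the medium non-acidic for the glycal.

**Step 13**
Reactants: 16 silylated glycal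
Product: 18 C3 lactol 6-[(1S)-1-(benzyloxymethoxy)ethyl]-4-(tert-butyldimethylsilyloxy)-3,5-dimethyltetrahydro-2H-pyran-2,3-diol (anomeric mixture), via glycal epoxide 17 (not isolated)
Conditions: DMDO (acetone), CH2Cl2, 0 °C; evaporate; THF/H2O, 0 °C → rt
Reagents that add atoms: dimethyldioxirane, CC1(C)OO1; water, O
Why: In this glycal epoxidation, A(1,2) strain with the C4 methyl holds the C5 OTBS group pseudo-axial so that it blocks its own face, oxygen arrives anti to it and sets 4R, and water then opens the anhydro sugar only at the acetal carbon C3.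

**Step 14**
Reactants: 18 C3 lactol
Product: 19 (2S,3S,4R,5R,6S)-6-(benzyloxymethoxy)-3-(tert-butyldimethylsilyloxy)-2,4-dimethylheptane-1,2,5-triol
Conditions: NaBH4, EtOH/THF, 0 °C → rt
Reagents that add atoms: none
Why: Borohydride reduction of the open hydroxy aldehyde tautomer drains the lactol and frees O7 from the ring, which is needed because an aldol on the lactol itself would leave O4–H free to lactonise onto C1.

**Step 15**
Reactants: 19 C3,C4,C7 triol
Product: 20 (2S,3S,4R,5R,6S)-6-(benzyloxymethoxy)-3-(tert-butyldimethylsilyloxy)-2,4-dimethyl-1,2,5-tris(triethylsilyloxy)heptane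
Conditions: TESOTf (excess), 2,6-lutidine, CH2Cl2, 0 °C → rt
Reagents that add atoms: triethylsilyl trifluoromethanesulfonate, CC[Si](CC)(CC)OS(=O)(=O)C(F)(F)F
Why: Exhaustive silylation with the reactive triflate covers the primary, secondary and tertiary hydroxyls in one operation.

**Step 16**
Reactants: 20 tris(triethylsilyl) ether
Product: 21 (2R,3S,4R,5R,6S)-6-(benzyloxymethoxy)-3-(tert-butyldimethylsilyloxy)-2,4-dimethyl-2,5-bis(triethylsilyloxy)heptanal
Conditions: (COCl)2, DMSO, CH2Cl2, −78 → −30 °C; Et3N, −78 °C → rt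
Reagents that add atoms: none
Why: Swern conditions cleave and oxidise primary triethylsilyl ethers directly, whereas the secondary and tertiary ones are too hindered for the chlorosulfonium salt, which gives the non-enolisable C3 aldehyde.

**Step 17**
Reactants: 21 C3 aldehyde; 22 (R)-4-benzyl-3-propionyloxazolidin-2-one
Product: 24 (R)-4-benzyl-3-[(2R,3R)-8-(benzyloxymethoxy)-5-(tert-butyldimethylsilyloxy)-3-hydroxy-2,4,6-trimethyl-4,7-bis(triethylsilyloxy)nonanoyl]oxazolidin-2-one, via Z boron enolate 23 (not isolated)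
Conditions: 22, n-Bu2BOTf, Et3N, CH2Cl2, −78 → 0 °C; 21, −78 → 0 °C; pH 7 buffer, MeOH, H2O2, 0 °C
Reagents that add atoms: dibutylboron trifluoromethanesulfonate, CCCCB(CCCC)OS(=O)(=O)C(F)(F)F (boron only in 23)
Why: In the Evans syn aldol the Z boron enolate reacts through a Zimmerman–Traxler chair whose face is fixed by the (R)-benzyl auxiliary, which gives 2R,3R, and the α-quaternary aldehyde has only a weak facial bias towards Z enolates, so reagent control should prevail.

**Step 18**
Reactants: 24 aldol adduct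
Product: 25 3-O-tert-butyldimethylsilyl ether of 24
Conditions: TBSOTf, 2,6-lutidine, CH2Cl2, 0 °C → rt
Reagents that add atoms: tert-butyldimethylsilyl trifluoromethanesulfonate, CC(C)(C)[Si](C)(C)OS(=O)(=O)C(F)(F)F
Why: Silyl triflate silylation under non-nucleophilic base caps the hindered C3 hydroxyl without retro-aldol and blocks β-lactone formation later.

**Step 19**
Reactants: 25 protected imide
Product: 27 8-(benzyloxymethoxy)-3,5-bis(tert-butyldimethylsilyloxy)-2,4,6-trimethyl-4,7-bis(triethylsilyloxy)nonanoic acid, via peroxy acid 26 (not isolated)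
Conditions: LiOH, H2O2, THF/H2O, 0 °C; Na2SO3; aq. KHSO4 to pH 4
Reagents that add atoms: hydrogen peroxide, OO
Why: In this hydroperoxide-mediated auxiliary cleavage the small α-effect nucleophile attacks the exocyclic carbonyl even of hindered imides and does not epimerise C2.

**Step 20**
Reactants: 27 C1 acid
Product: 28 seco acid 8-hydroxy-3,5-bis(tert-butyldimethylsilyloxy)-2,4,6-trimethyl-4,7-bis(triethylsilyloxy)nonanoic acid
Conditions: H2 (1 atm), Pd(OH)2/C, EtOAc, rt
Reagents that add atoms: none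
Why: Neutral hydrogenolysis of the benzyl part of the BOM acetal and collapse of the resulting hemiformal free only O8–H, and all silyl ethers persist in the aprotic solvent.

**Step 21**
Reactants: 28 seco acid
Product: 30 nine-membered lactone with 3,5-bis-O-TBS and 4,7-bis-O-TES protection, via mixed anhydride 29 (not isolated)
Conditions: 2-methyl-6-nitrobenzoic anhydride (MNBA), DMAP, CH2Cl2 (about 2 mM), syringe-pump addition, rt → 40 °C
Reagents that add atoms: 2-methyl-6-nitrobenzoic anhydride, Cc1cccc([N+](=O)[O-])c1C(=O)OC(=O)c1c(C)cccc1[N+](=O)[O-] (aroyl group only in 29)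
Why: In the Shiina macrolactonisation the mixed anhydride forms chemoselectively and DMAP acyl transfer at high dilution closes O9–C1 with retention at C8, with O8–H as the only free hydroxyl and a fully substituted chain that favours folded conformers.

**Step 22**
Reactants: 30 protected lactone
Product: 31 7-hydroxy lactone (3,5-bis-O-TBS, 4-O-TES)
Conditions: PPTS (cat.), MeOH/CH2Cl2, 0 °C
Reagents that add atoms: none
Why: Acid-catalysed methanolysis discriminates by size and environment, because the secondary OTES at C7 is far more labile than the TBS ethers and than the tertiary OTES buried between them.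

**Step 23**
Reactants: 32 (R)-hept-1-yn-3-ol
Product: 33 (R)-3-(tert-butyldimethylsilyloxy)hept-1-yne
Conditions: TBSCl, imidazole, DMF, rt
Reagents that add atoms: tert-butyl(chloro)dimethylsilane, CC(C)(C)[Si](C)(C)Cl
Why: Standard O-silylation leaves C4′ untouched.

**Step 24**
Reactants: 33 silyl ether
Product: 35 (R)-4-(tert-butyldimethylsilyloxy)oct-2-ynoic acid, via lithium acetylide 34 (not isolated)
Conditions: n-BuLi, THF, −78 °C; CO2; cold 1 M HCl
Reagents that add atoms: carbon dioxide, O=C=O; n-butyllithium, [Li]CCCC (lithium only in 34)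
Why: Carboxylation of the terminal acetylide adds C1′ without affecting the propargylic stereocentre.

**Step 25**
Reactants: 31 7-hydroxy lactone; 35 ynoic acid
Product: 37 C7 (R)-4-(tert-butyldimethylsilyloxy)oct-2-ynoate of 31, via mixed anhydride 36 (not isolated)
Conditions: 35, 2,4,6-Cl3C6H2COCl, Et3N, toluene, rt; then 31, DMAP, 0 °C → rt
Reagents that add atoms: 2,4,6-trichlorobenzoyl chloride, O=C(Cl)c1c(Cl)cc(Cl)cc1Cl (aroyl group only in 36)
Why: In the Yamaguchi esterification the rod-like alkynoyl unit is a sterically small acyl donor for the hindered C7 hydroxyl, and using the alkyne avoids DMAP-induced isomerisation of a Z-enoate.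

**Step 26**
Reactants: 37 fully silylated ynoate
Product: 38 tetraol ynoate (3,4,5,4′-tetrahydroxy)
Conditions: HF·pyridine, pyridine, THF, 0 °C → rt; cold pH 7 buffer
Reagents that add atoms: none
Why: Buffered fluoride-mediated global desilylation is used at the alkyne stage, where the freed C4′ hydroxyl cannot reach C1′, so butenolide formation with loss of the macrolide is geometrically excluded.

**Step 27**
Reactants: 38 tetraol ynoate
Product: 39 (3R,4R,5R,6S,7S,8R,9S)-4,5,6-trihydroxy-3,5,7,9-tetramethyl-2-oxooxonan-8-yl (2Z,4R)-4-hydroxyoct-2-enoate (CNP0205075.2)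
Conditions: H2 (1 atm), Pd/CaCO3 poisoned with Pb(OAc)2, quinoline, EtOAc, 0 °C → rt, stopped at one equivalent of H2
Reagents that add atoms: none
Why: Lindlar semi-hydrogenation delivers H2 syn on the poisoned surface and gives the Z-enoate, and keeping this neutral step for last means the lactonisation-prone Z-γ-hydroxy enoate never meets acid, base or fluoride.

**Compound list**
1 | ethyl (S)-lactate | CCOC(=O)[C@H](C)O | starting material
2 | ethyl (S)-2-(tert-butyldiphenylsilyloxy)propanoate | CCOC(=O)[C@H](C)O[Si](c1ccccc1)(c1ccccc1)C(C)(C)C | intermediate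
3 | (S)-2-(tert-butyldiphenylsilyloxy)propanal | C[C@H](O[Si](c1ccccc1)(c1ccccc1)C(C)(C)C)C=O | intermediate
4 | pentan-3-one | CCC(=O)CC | starting material
5 | sodium 2-methyl-3-oxopent-1-en-1-olate | CCC(=O)C(C)=C[O-].[Na+] | intermediate
6 | 1-hydroxy-2-methylpent-1-en-3-one (enol of 2-methyl-3-oxopentanal) | CCC(=O)C(C)=CO | intermediate
7 | (E)-1-methoxy-2-methylpent-1-en-3-one | CCC(=O)/C(C)=C/OC | intermediate
8 | (1E,3Z)-1-methoxy-2-methyl-3-(trimethylsilyloxy)penta-1,3-diene | CO/C=C(C)/C(O[Si](C)(C)C)=C/C | intermediate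
9 | (2R,3R,6S)-2-[(1S)-1-(tert-butyldiphenylsilyloxy)ethyl]-6-methoxy-3,5-dimethyl-4-(trimethylsilyloxy)-3,6-dihydro-2H-pyran | C[C@H](O[Si](c1ccccc1)(c1ccccc1)C(C)(C)C)[C@@H]1O[C@H](OC)C(C)=C(O[Si](C)(C)C)[C@@H]1C | intermediate
10 | (2R,3R)-2-[(1S)-1-(tert-butyldiphenylsilyloxy)ethyl]-3,5-dimethyl-2,3-dihydro-4H-pyran-4-one | C[C@H](O[Si](c1ccccc1)(c1ccccc1)C(C)(C)C)[C@@H]1OC=C(C)C(=O)[C@@H]1C | intermediate
11 | (2R,3S,4R)-2-[(1S)-1-(tert-butyldiphenylsilyloxy)ethyl]-3,5-dimethyl-3,4-dihydro-2H-pyran-4-ol | C[C@H](O[Si](c1ccccc1)(c1ccccc1)C(C)(C)C)[C@@H]1OC=C(C)[C@H](O)[C@@H]1C | intermediate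
12 | (2R,3S,4S)-2-[(1S)-1-(tert-butyldiphenylsilyloxy)ethyl]-3,5-dimethyl-3,4-dihydro-2H-pyran-4-yl 4-nitrobenzoate | C[C@H](O[Si](c1ccccc1)(c1ccccc1)C(C)(C)C)[C@@H]1OC=C(C)[C@@H](OC(=O)c2ccc(cc2)[N+](=O)[O-])[C@@H]1C | intermediate
13 | (2R,3S,4S)-2-[(1S)-1-hydroxyethyl]-3,5-dimethyl-3,4-dihydro-2H-pyran-4-yl 4-nitrobenzoate | C[C@H](O)[C@@H]1OC=C(C)[C@@H](OC(=O)c2ccc(cc2)[N+](=O)[O-])[C@@H]1C | intermediate
14 | (2R,3S,4S)-2-[(1S)-1-(benzyloxymethoxy)ethyl]-3,5-dimethyl-3,4-dihydro-2H-pyran-4-yl 4-nitrobenzoate | C[C@H](OCOCc1ccccc1)[C@@H]1OC=C(C)[C@@H](OC(=O)c2ccc(cc2)[N+](=O)[O-])[C@@H]1C | intermediate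
15 | (2R,3S,4S)-2-[(1S)-1-(benzyloxymethoxy)ethyl]-3,5-dimethyl-3,4-dihydro-2H-pyran-4-ol | C[C@H](OCOCc1ccccc1)[C@@H]1OC=C(C)[C@@H](O)[C@@H]1C | intermediate
16 | (2R,3R,4S)-2-[(1S)-1-(benzyloxymethoxy)ethyl]-4-(tert-butyldimethylsilyloxy)-3,5-dimethyl-3,4-dihydro-2H-pyran | C[C@H](OCOCc1ccccc1)[C@@H]1OC=C(C)[C@@H](O[Si](C)(C)C(C)(C)C)[C@@H]1C | intermediate
17 | C3–C4 epoxide of 16, oxirane oxygen anti to the C5 OTBS group | C[C@H](OCOCc1ccccc1)[C@@H]1O[C@@H]2O[C@]2(C)[C@@H](O[Si](C)(C)C(C)(C)C)[C@@H]1C | intermediate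
18 | C3 lactol (4R, anomeric mixture), 6-[(1S)-1-(benzyloxymethoxy)ethyl]-4-(tert-butyldimethylsilyloxy)-3,5-dimethyltetrahydro-2H-pyran-2,3-diol | C[C@H](OCOCc1ccccc1)[C@@H]1OC(O)[C@](C)(O)[C@@H](O[Si](C)(C)C(C)(C)C)[C@@H]1C | intermediate
19 | (2S,3S,4R,5R,6S)-6-(benzyloxymethoxy)-3-(tert-butyldimethylsilyloxy)-2,4-dimethylheptane-1,2,5-triol | C[C@H](OCOCc1ccccc1)[C@H](O)[C@@H](C)[C@H](O[Si](C)(C)C(C)(C)C)[C@@](C)(O)CO | intermediate
20 | (2S,3S,4R,5R,6S)-6-(benzyloxymethoxy)-3-(tert-butyldimethylsilyloxy)-2,4-dimethyl-1,2,5-tris(triethylsilyloxy)heptane | C[C@H](OCOCc1ccccc1)[C@H](O[Si](CC)(CC)CC)[C@@H](C)[C@H](O[Si](C)(C)C(C)(C)C)[C@@](C)(O[Si](CC)(CC)CC)CO[Si](CC)(CC)CC | intermediate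
21 | (2R,3S,4R,5R,6S)-6-(benzyloxymethoxy)-3-(tert-butyldimethylsilyloxy)-2,4-dimethyl-2,5-bis(triethylsilyloxy)heptanal | C[C@H](OCOCc1ccccc1)[C@H](O[Si](CC)(CC)CC)[C@@H](C)[C@H](O[Si](C)(C)C(C)(C)C)[C@@](C)(O[Si](CC)(CC)CC)C=O | intermediate
22 | (R)-4-benzyl-3-propionyloxazolidin-2-one | CCC(=O)N1[C@H](Cc2ccccc2)COC1=O | starting material
23 | Z dibutylboron enolate of 22 | C/C=C(\OB(CCCC)CCCC)N1[C@H](Cc2ccccc2)COC1=O | intermediate
24 | syn aldol adduct (2R,3R; C4–C8 as in 21) | C[C@H](OCOCc1ccccc1)[C@H](O[Si](CC)(CC)CC)[C@@H](C)[C@H](O[Si](C)(C)C(C)(C)C)[C@@](C)(O[Si](CC)(CC)CC)[C@H](O)[C@@H](C)C(=O)N1[C@H](Cc2ccccc2)COC1=O | intermediate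
25 | 3-O-TBS ether of 24 | C[C@H](OCOCc1ccccc1)[C@H](O[Si](CC)(CC)CC)[C@@H](C)[C@H](O[Si](C)(C)C(C)(C)C)[C@@](C)(O[Si](CC)(CC)CC)[C@H](O[Si](C)(C)C(C)(C)C)[C@@H](C)C(=O)N1[C@H](Cc2ccccc2)COC1=O | intermediate
26 | C1 peroxy acid | C[C@H](OCOCc1ccccc1)[C@H](O[Si](CC)(CC)CC)[C@@H](C)[C@H](O[Si](C)(C)C(C)(C)C)[C@@](C)(O[Si](CC)(CC)CC)[C@H](O[Si](C)(C)C(C)(C)C)[C@@H](C)C(=O)OO | intermediate
27 | 8-(benzyloxymethoxy)-3,5-bis(tert-butyldimethylsilyloxy)-2,4,6-trimethyl-4,7-bis(triethylsilyloxy)nonanoic acid | C[C@H](OCOCc1ccccc1)[C@H](O[Si](CC)(CC)CC)[C@@H](C)[C@H](O[Si](C)(C)C(C)(C)C)[C@@](C)(O[Si](CC)(CC)CC)[C@H](O[Si](C)(C)C(C)(C)C)[C@@H](C)C(=O)O | intermediate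
28 | seco acid (8-hydroxy) | C[C@H](O)[C@H](O[Si](CC)(CC)CC)[C@@H](C)[C@H](O[Si](C)(C)C(C)(C)C)[C@@](C)(O[Si](CC)(CC)CC)[C@H](O[Si](C)(C)C(C)(C)C)[C@@H](C)C(=O)O | intermediate
29 | mixed anhydride of 28 and 2-methyl-6-nitrobenzoic acid | C[C@H](O)[C@H](O[Si](CC)(CC)CC)[C@@H](C)[C@H](O[Si](C)(C)C(C)(C)C)[C@@](C)(O[Si](CC)(CC)CC)[C@H](O[Si](C)(C)C(C)(C)C)[C@@H](C)C(=O)OC(=O)c1c(C)cccc1[N+](=O)[O-] | intermediate
30 | protected nine-membered lactone (3,5-OTBS, 4,7-OTES) | CC[Si](CC)(CC)O[C@@H]1[C@@H](C)[C@H](O[Si](C)(C)C(C)(C)C)[C@@](C)(O[Si](CC)(CC)CC)[C@H](O[Si](C)(C)C(C)(C)C)[C@@H](C)C(=O)O[C@H]1C | intermediate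
31 | 7-hydroxy lactone (3,5-OTBS, 4-OTES) | O[C@@H]1[C@@H](C)[C@H](O[Si](C)(C)C(C)(C)C)[C@@](C)(O[Si](CC)(CC)CC)[C@H](O[Si](C)(C)C(C)(C)C)[C@@H](C)C(=O)O[C@H]1C | intermediate
32 | (R)-hept-1-yn-3-ol | CCCC[C@@H](O)C#C | starting material
33 | (R)-3-(tert-butyldimethylsilyloxy)hept-1-yne | CCCC[C@@H](O[Si](C)(C)C(C)(C)C)C#C | intermediate
34 | lithium acetylide of 33 | CCCC[C@@H](O[Si](C)(C)C(C)(C)C)C#C[Li] | intermediate
35 | (R)-4-(tert-butyldimethylsilyloxy)oct-2-ynoic acid | CCCC[C@@H](O[Si](C)(C)C(C)(C)C)C#CC(=O)O | intermediate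
36 | mixed anhydride of 35 and 2,4,6-trichlorobenzoic acid | CCCC[C@@H](O[Si](C)(C)C(C)(C)C)C#CC(=O)OC(=O)c1c(Cl)cc(Cl)cc1Cl | intermediate
37 | fully silylated C7 ynoate | CCCC[C@@H](O[Si](C)(C)C(C)(C)C)C#CC(=O)O[C@@H]1[C@@H](C)[C@H](O[Si](C)(C)C(C)(C)C)[C@@](C)(O[Si](CC)(CC)CC)[C@H](O[Si](C)(C)C(C)(C)C)[C@@H](C)C(=O)O[C@H]1C | intermediate
38 | tetraol ynoate | CCCC[C@@H](O)C#CC(=O)O[C@@H]1[C@@H](C)[C@H](O)[C@@](C)(O)[C@H](O)[C@@H](C)C(=O)O[C@H]1C | intermediate
39 | CNP0205075.2 (2R,3R,4R,5S,6S,7R,8S,4′R,2′Z in target numbering) | CCCC[C@@H](O)/C=C\C(=O)O[C@@H]1[C@@H](C)[C@H](O)[C@@](C)(O)[C@H](O)[C@@H](C)C(=O)O[C@H]1C | target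

**Total step count:** 27
**Longest linear sequence:** 23 steps (4 → steps 3–22 → steps 25–27)

**Three steps most likely to fail**

1. Step 21 (closure of the nine-membered lactone). Intermolecular acylation may outrun the slow, strained closure. Triethylsilyl migration from O7 to O8 before acylation would divert the closure to the wrong oxygen.
 - Fallback: it sets out from 21 and returns at 30, and it closes the ring at C2–C3 instead of at O9–C1.
 - Hydrogenolysis of the BOM group of 21 (H2, Pd(OH)2/C, EtOAc) gives the C8 hydroxy aldehyde F1.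
 - Acylation with 2-bromopropanoyl bromide and pyridine gives the α-bromo ester F2.
 - A SmI2-mediated intramolecular Reformatsky reaction (THF, high dilution, −78 → 0 °C) gives the β-hydroxy nonanolide F3. This reaction type is suited to medium rings because samarium ties the enolate and the aldehyde together.
 - The 2R,3R isomer is separated and silylated (TBSOTf, 2,6-lutidine) to 30.

2. Step 8 (inversion at C5). The carboxylate may attack C3 with allylic shift. The substrate may also ionise to the allyl oxocarbenium ion with loss of stereochemical integrity, or undergo elimination.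
 - Fallback: it sets out from 11 and returns at 12, and it transfers oxygen by a sigmatropic shift instead of a displacement.
 - Acetylation (Ac2O, pyridine) gives the allylic acetate F4.
 - Ferrier-type thiolysis (PhSH, BF3·OEt2, CH2Cl2, −40 °C) gives the axial phenyl thioglycoside F5, with sulfur on the face opposite the C7 side chain.
 - mCPBA at −78 °C gives the sulfoxide F6.
 - Mislow–Evans [2,3] rearrangement with Et2NH as thiophile delivers oxygen suprafacially to C5 and gives the 5S allylic alcohol F7.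
 - Acylation with 4-nitrobenzoyl chloride and pyridine gives 12.

3. Step 6 (key cyclocondensation). The hindered aldehyde may convert slowly under the weak Lewis acid. Felkin facial selectivity may be insufficient, the reaction may leak into the stepwise aldol pathway, and C6 may epimerise during the acid treatment.
 - Fallback: it sets out from 7 and 3 and returns at 10, and it makes the same two bonds in two separate, reagent-controlled events.
 - The Z enol diisopinocampheylborinate of 7 is formed with Ipc2BOTf and i-Pr2NEt in CH2Cl2 at −78 °C, using the antipode that reinforces Felkin attack.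
 - It adds to 3 and gives the syn aldol F8.
 - Catalytic TFA then closes the ring by conjugate addition of O7–H to C3 and loss of methanol, which gives 10.

**Further compounds**
F1 | step 21 | C8 hydroxy C3 aldehyde | C[C@H](O)[C@H](O[Si](CC)(CC)CC)[C@@H](C)[C@H](O[Si](C)(C)C(C)(C)C)[C@@](C)(O[Si](CC)(CC)CC)C=O
F2 | step 21 | C8 2-bromopropanoate of F1 | C[C@H](OC(=O)C(C)Br)[C@H](O[Si](CC)(CC)CC)[C@@H](C)[C@H](O[Si](C)(C)C(C)(C)C)[C@@](C)(O[Si](CC)(CC)CC)C=O
F3 | step 21 | 3-hydroxy nine-membered lactone (5-OTBS, 4,7-OTES) | CC[Si](CC)(CC)O[C@@H]1[C@@H](C)[C@H](O[Si](C)(C)C(C)(C)C)[C@@](C)(O[Si](CC)(CC)CC)[C@H](O)[C@@H](C)C(=O)O[C@H]1C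
F4 | step 8 | acetate of 11 | C[C@H](O[Si](c1ccccc1)(c1ccccc1)C(C)(C)C)[C@@H]1OC=C(C)[C@H](OC(C)=O)[C@@H]1C
F5 | step 8 | phenyl 2,3-unsaturated thioglycoside (S at C3, C4=C5) | C[C@H](O[Si](c1ccccc1)(c1ccccc1)C(C)(C)C)[C@@H]1O[C@@H](Sc2ccccc2)C(C)=C[C@@H]1C
F6 | step 8 | sulfoxide of F5 | C[C@H](O[Si](c1ccccc1)(c1ccccc1)C(C)(C)C)[C@@H]1O[C@@H](S(=O)c2ccccc2)C(C)=C[C@@H]1C
F7 | step 8 | 5S allylic alcohol (C8 OTBDPS) | C[C@H](O[Si](c1ccccc1)(c1ccccc1)C(C)(C)C)[C@@H]1OC=C(C)[C@@H](O)[C@@H]1C
F8 | step 6 | syn aldol of 7 and 3 | CO/C=C(C)/C(=O)[C@H](C)[C@@H](O)[C@H](C)O[Si](c1ccccc1)(c1ccccc1)C(C)(C)C
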